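The C6–C7 bond of ring B is the disconnection on which everything rests. The C6 ketone and the C7 acetoxy carbinol, flanked by the ring-fusion carbon C5 and the tertiary carbinol C8, form an α-ketol, the product pattern of a benzoin reaction; the key step exploits exactly this C6/C7 array. A carbene-catalysed intramolecular benzoin closes ring B, forms C6–C7, places the ketone at C6 and sets the C7 carbinol in one operation. Its precursor is a 6,7-seco dialdehyde that already carries ring A, the spiro tetrahydrofuran ring C with the C13 ethynyl and silyloxymethyl groups, and the silylated C8 carbinol; it comes from (+)-sclareolide and 2-bromoallyl alcohol.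

Key step: step 15

Remark: labdane numbering is used throughout; it is assumed that the acid-equilibrated ester of step 1 is mainly the tetrasubstituted C8=C9 isomer and can be separated from its minor alkene isomers.

Step 1
Reactants: 1 (+)-sclareolide
Product: 2 methyl 13,14,15,16-tetranorlabd-8-en-12-oate
Conditions: conc. H2SO4, MeOH, reflux
Reagents that add atoms: methanol (CO)
Why: Acid-catalysed lactone methanolysis with E1 dehydration of the C8 tertiary alcohol and equilibration of the alkene isomers should lead to the tetrasubstituted C8=C9 ester as the thermodynamic product (minor trisubstituted and exocyclic isomers removed by chromatography), leaving C5 and C10 untouched.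

Step 2
Reactants: 2 methyl 13,14,15,16-tetranorlabd-8-en-12-oate
Product: 3 13,14,15,16-tetranorlabd-8-en-12-ol
Conditions: LiAlH4, THF, 0 °C to rt
Reagents that add atoms: none
Why: LiAlH4 reduction of the ester gives the primary alcohol while the isolated tetrasubstituted alkene is inert to hydride.

Step 3
Reactants: 3 13,14,15,16-tetranorlabd-8-en-12-ol
Product: 4 12-bromo-13,14,15,16-tetranorlabd-8-ene
Conditions: CBr4, PPh3, CH2Cl2, 0 °C
Reagents that add atoms: carbon tetrabromide (BrC(Br)(Br)Br)
Why: Appel bromination replaces the unhindered primary hydroxyl by SN2 attack of bromide on the alkoxyphosphonium ion.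

Step 4
Reactants: 4 12-bromo-13,14,15,16-tetranorlabd-8-ene; 5 2-bromoallyl alcohol
Product: 6 15-norlabda-8,13(14)-dien-16-ol
Conditions: NiBr2(MeOCH2CH2OMe) (10 mol %), 4,4′-di-tert-butyl-2,2′-bipyridine (10 mol %), Mn powder, NaI (25 mol %), DMPU, rt
Reagents that add atoms: none
Why: Nickel-catalysed reductive cross-electrophile coupling unites the alkenyl bromide (oxidative addition to low-valent nickel) and the primary alkyl bromide (radical capture) to form the C12–C13 bond, and this coupling type tolerates free hydroxyl groups.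

Step 5
Reactants: 6 15-norlabda-8,13(14)-dien-16-ol
Product: 7 (13S)-13,14-epoxy-15-norlabd-8-en-16-ol
Conditions: Ti(OiPr)4 (10 mol %), L-(+)-diethyl tartrate (12 mol %), t-BuOOH, 4 Å molecular sieves, CH2Cl2, −20 °C
Reagents that add atoms: tert-butyl hydroperoxide (CC(C)(C)OO)
Why: Sharpless asymmetric epoxidation of the 2-substituted allylic alcohol with the L-(+)-tartrate ligand should deliver oxygen to a single face of the C13=C14 alkene under reagent control and set C13 as S, while the tetrasubstituted C8=C9 alkene, which has no allylic hydroxyl to bind titanium, is not epoxidised.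

Step 6
Reactants: 7 (13S)-13,14-epoxy-15-norlabd-8-en-16-ol
Product: 8 (13R)-16-(tert-butyldimethylsilyloxy)-13,14-epoxy-15-norlabd-8-ene
Conditions: TBSCl, imidazole, CH2Cl2, rt
Reagents that add atoms: tert-butyldimethylsilyl chloride (CC(C)(C)[Si](C)(C)Cl)
Why: Silylation of the primary alcohol fixes C16 as the silyl ether so that the two oxygenated carbons on C13 stay distinguishable when the epoxide is opened later (the descriptor changes by priority only).

Step 7
Reactants: 8 (13R)-16-(tert-butyldimethylsilyloxy)-13,14-epoxy-15-norlabd-8-ene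
Product: 9 (13R)-16-(tert-butyldimethylsilyloxy)-13,14-epoxy-15-norlabd-8-en-7-one
Conditions: CrO3, 3,5-dimethylpyrazole, CH2Cl2, −20 °C
Reagents that add atoms: chromium trioxide (O=[Cr](=O)=O)
Why: Allylic oxidation with the CrO3–3,5-dimethylpyrazole complex should convert the ring methylene C7, whose axial C–H bond overlaps with the alkene and which is less crowded than C11, into the enone under buffered conditions that a 2,2-disubstituted epoxide and a silyl ether withstand.

Step 8
Reactants: 9 (13R)-16-(tert-butyldimethylsilyloxy)-13,14-epoxy-15-norlabd-8-en-7-one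
Product: 10 (13R)-16-(tert-butyldimethylsilyloxy)-8α,9α:13,14-diepoxy-15-norlabdan-7-one
Conditions: H2O2 (30 %), NaOH, MeOH/THF, 0 °C to rt
Reagents that add atoms: hydrogen peroxide (OO)
Why: Weitz–Scheffer nucleophilic epoxidation, in which hydroperoxide adds to C9 along the axial trajectory anti to the C10 methyl group and the enolate closes onto oxygen, so that the 8α,9α-epoxide (new stereocentres C8 and C9) should result.

Step 9
Reactants: 10 (13R)-16-(tert-butyldimethylsilyloxy)-8α,9α:13,14-diepoxy-15-norlabdan-7-one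
Product: 12 (13S)-16-(tert-butyldimethylsilyloxy)-9α,13-epoxy-15-norlabd-7-en-14-ol, via 9α-hydroxy-7-ene side-chain epoxide 11 (not isolated)
Conditions: N2H4·H2O, AcOH, MeOH, 0 °C to rt; aqueous work-up; then PPTS (cat.), CH2Cl2, rt
Reagents that add atoms: none
Why: Wharton transposition (hydrazone, epoxide opening, loss of N2) moves the alkene to C7=C8 and leaves the C9 oxygen as the α tertiary alcohol with retention, and mild acid then lets this alcohol open the side-chain epoxide at its tertiary carbon C13 in a 5-exo mode with inversion, which closes ring C and fixes C13.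

Step 10
Reactants: 12 (13S)-16-(tert-butyldimethylsilyloxy)-9α,13-epoxy-15-norlabd-7-en-14-ol
Product: 13 (13R)-16-(tert-butyldimethylsilyloxy)-9α,13-epoxy-15-norlabd-7-en-14-al
Conditions: Dess–Martin periodinane, pyridine, CH2Cl2, rt
Reagents that add atoms: none
Why: Dess–Martin oxidation of the primary alcohol gives an aldehyde on the fully substituted C13, which cannot epimerise.

Step 11
Reactants: 13 (13R)-16-(tert-butyldimethylsilyloxy)-9α,13-epoxy-15-norlabd-7-en-14-al
Product: 14 (13S)-16-(tert-butyldimethylsilyloxy)-9α,13-epoxylabd-7-en-14-yne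
Conditions: dimethyl (1-diazo-2-oxopropyl)phosphonate, K2CO3, MeOH, 0 °C to rt
Reagents that add atoms: dimethyl (1-diazo-2-oxopropyl)phosphonate (COP(=O)(OC)C(=[N+]=[N-])C(C)=O)
Why: Seyferth–Gilbert homologation with the Ohira–Bestmann reagent converts the non-enolisable aldehyde into the terminal alkyne C14≡C15 under mild carbonate conditions.

Step 12
Reactants: 14 (13S)-16-(tert-butyldimethylsilyloxy)-9α,13-epoxylabd-7-en-14-yne
Product: 16 (13S)-16-(tert-butyldimethylsilyloxy)-9α,13-epoxylabd-6-en-14-yn-8β-ol, via 7α-phenylselanyl-8β-ol 15 (not isolated)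
Conditions: N-(phenylseleno)phthalimide, H2O, PPTS (cat.), CH2Cl2, rt; then H2O2 (30 %), pyridine, 0 °C to rt
Reagents that add atoms: water (O)
Why: Hydroxyselenation followed by selenoxide syn-elimination, in which the reversibly formed α-seleniranium ion is opened by water at the tertiary C8 from the β face in the trans-diaxial sense (7α-selenide and 8β-hydroxyl, setting C8) and the selenoxide can eliminate only toward C6, which gives the transposed 6-ene while the less nucleophilic alkyne is left alone.

Step 13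
Reactants: 16 (13S)-16-(tert-butyldimethylsilyloxy)-9α,13-epoxylabd-6-en-14-yn-8β-ol
Product: 17 (13S)-16-(tert-butyldimethylsilyloxy)-9α,13-epoxy-8β-(triethylsilyloxy)labd-6-en-14-yne
Conditions: TESOTf, 2,6-lutidine, CH2Cl2, −78 to 0 °C
Reagents that add atoms: triethylsilyl trifluoromethanesulfonate (CC[Si](CC)(CC)OS(=O)(=O)C(F)(F)F)
Why: Silylation of the hindered tertiary allylic alcohol with the reactive silyl triflate under 2,6-lutidine buffering protects the C8 oxygen so that it cannot form a lactol with the C6 aldehyde later.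

Step 14
Reactants: 17 (13S)-16-(tert-butyldimethylsilyloxy)-9α,13-epoxy-8β-(triethylsilyloxy)labd-6-en-14-yne
Product: 18 (13S)-16-(tert-butyldimethylsilyloxy)-9α,13-epoxy-8β-(triethylsilyloxy)-6,7-secolabd-14-yne-6,7-dial
Conditions: O3, CH2Cl2, −78 °C (Sudan red end point); then PPh3, −78 °C to rt
Reagents that add atoms: ozone ([O-][O+]=O)
Why: Ozonolysis with reductive work-up cleaves the cis-disubstituted alkene, which reacts with ozone far faster than the terminal alkyne, and the C5 formyl group stays in the more stable equatorial position trans to the C10 substituent.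

Step 15
Reactants: 18 (13S)-16-(tert-butyldimethylsilyloxy)-9α,13-epoxy-8β-(triethylsilyloxy)-6,7-secolabd-14-yne-6,7-dial
Product: 19 (13S)-16-(tert-butyldimethylsilyloxy)-9α,13-epoxy-7β-hydroxy-8β-(triethylsilyloxy)labd-14-yn-6-one
Conditions: 2-(pentafluorophenyl)-6,7-dihydro-5H-pyrrolo[2,1-c][1,2,4]triazol-2-ium tetrafluoroborate (20 mol %), iPr2NEt (20 mol %), CH2Cl2, rt to 40 °C
Reagents that add atoms: none
Why: Deprotonation of the triazolium salt gives the carbene, which adds to the C6 aldehyde (α-CH, against the α-quaternary, α-silyloxy C7 aldehyde) and after proton transfer forms the enaminol acyl-anion equivalent; this attacks the more electrophilic C7 aldehyde, and the catalyst is expelled from the tetrahedral adduct. The closest known reaction type is the carbene-catalysed intramolecular cross-benzoin cyclisation of dialdehydes. Ring B closes in a 6-exo-trig mode, C6 attacking the C7 carbonyl carbon whose oxygen stays outside the new ring. The new stereocentre C7 is controlled by a chair transition state with the aldehyde oxygen pseudo-equatorial and hydrogen-bonded to the enaminol hydroxyl, and by reversibility (retro-benzoin and enediol tautomerism under the amine base), both of which should favour the equatorial 7β-hydroxyl that avoids the axial C9 oxygen. The step needs the 6-oxo-7-ol regiochemistry and retention of the trans ring fusion at C5: the oxygenated quaternary C8 makes the C7 aldehyde a poor donor and a good acceptor, the silyl ether on the C8 oxygen blocks lactol formation and redox esterification, and the weak amine base should leave the silyl group in place and C5 in its more stable equatorial arrangement.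

Step 16
Reactants: 19 (13S)-16-(tert-butyldimethylsilyloxy)-9α,13-epoxy-7β-hydroxy-8β-(triethylsilyloxy)labd-14-yn-6-one
Product: 20 (13S)-7β-acetoxy-16-(tert-butyldimethylsilyloxy)-9α,13-epoxy-8β-(triethylsilyloxy)labd-14-yn-6-one
Conditions: Ac2O, DMAP (cat.), pyridine, CH2Cl2, 0 °C to rt
Reagents that add atoms: acetic anhydride (CC(=O)OC(C)=O)
Why: DMAP-catalysed acetylation of the only free hydroxyl, the equatorial C7 carbinol, should be fast enough to outrun base-mediated ketol isomerisation.

Step 17
Reactants: 20 (13S)-7β-acetoxy-16-(tert-butyldimethylsilyloxy)-9α,13-epoxy-8β-(triethylsilyloxy)labd-14-yn-6-one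
Product: 21 (13S)-7β-acetoxy-9α,13-epoxy-8β,16-dihydroxylabd-14-yn-6-one
Conditions: HF·pyridine, pyridine, THF, 0 °C to rt
Reagents that add atoms: none
Why: Fluoride-mediated desilylation with buffered HF·pyridine removes the primary TBS and the tertiary TES ether in one operation under mildly acidic conditions that avoid acetate migration or epimerisation next to the ketone.

Step 18
Reactants: 21 (13S)-7β-acetoxy-9α,13-epoxy-8β,16-dihydroxylabd-14-yn-6-one
Product: 22 (13S)-7β-acetoxy-9α,13:15,16-diepoxy-8β-hydroxylabd-14-en-6-one (CNP0284584.1)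
Conditions: Mo(CO)6 (25 mol %), Et3N, Et2O, hν (350 nm), rt
Reagents that add atoms: none
Why: Alkynol cycloisomerisation, in which photochemically generated Mo(CO)5(NEt3) turns the terminal alkyne into a molybdenum vinylidene whose electrophilic carbon C15 is attacked by the C16 hydroxyl (5-endo ring closure), and protodemetalation under the basic conditions gives the acid-sensitive 2,3-dihydrofuran ring D without touching C13.

Compound list

1 | (+)-sclareolide [(3aR,5aS,9aS,9bR)-3a,6,6,9a-tetramethyldecahydronaphtho[2,1-b]furan-2(1H)-one] | C1C[C@H]2C(C)(C)CCC[C@]2(C)[C@H]3CC(=O)O[C@]13C | starting material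
2 | methyl 13,14,15,16-tetranorlabd-8-en-12-oate (5α-H, 10β-methyl, tetrasubstituted C8=C9) | C[C@]12CCCC(C)(C)[C@@H]1CCC(C)=C2CC(=O)OC | intermediate
3 | 13,14,15,16-tetranorlabd-8-en-12-ol | C[C@]12CCCC(C)(C)[C@@H]1CCC(C)=C2CCO | intermediate
4 | 12-bromo-13,14,15,16-tetranorlabd-8-ene | C[C@]12CCCC(C)(C)[C@@H]1CCC(C)=C2CCBr | intermediate
5 | 2-bromoallyl alcohol (2-bromoprop-2-en-1-ol) | OCC(Br)=C | starting material
6 | 15-norlabda-8,13(14)-dien-16-ol (C13 carries the methylene C14 and the hydroxymethyl C16) | C[C@]12CCCC(C)(C)[C@@H]1CCC(C)=C2CCC(=C)CO | intermediate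
7 | (13S)-13,14-epoxy-15-norlabd-8-en-16-ol | C[C@]12CCCC(C)(C)[C@@H]1CCC(C)=C2CC[C@]3(CO)CO3 | intermediate
8 | (13R)-16-(tert-butyldimethylsilyloxy)-13,14-epoxy-15-norlabd-8-ene (same spatial arrangement at C13 as in 7) | C[C@]12CCCC(C)(C)[C@@H]1CCC(C)=C2CC[C@]3(CO[Si](C)(C)C(C)(C)C)CO3 | intermediate
9 | (13R)-16-(tert-butyldimethylsilyloxy)-13,14-epoxy-15-norlabd-8-en-7-one | C[C@]12CCCC(C)(C)[C@@H]1CC(=O)C(C)=C2CC[C@]3(CO[Si](C)(C)C(C)(C)C)CO3 | intermediate
10 | (13R)-16-(tert-butyldimethylsilyloxy)-8α,9α:13,14-diepoxy-15-norlabdan-7-one | C[C@]12CCCC(C)(C)[C@@H]1CC(=O)[C@@]4(C)O[C@@]24CC[C@]3(CO[Si](C)(C)C(C)(C)C)CO3 | intermediate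
11 | (13R)-16-(tert-butyldimethylsilyloxy)-13,14-epoxy-15-norlabd-7-en-9α-ol | C[C@]12CCCC(C)(C)[C@@H]1CC=C(C)[C@]2(O)CC[C@]3(CO[Si](C)(C)C(C)(C)C)CO3 | intermediate
12 | (13S)-16-(tert-butyldimethylsilyloxy)-9α,13-epoxy-15-norlabd-7-en-14-ol | C[C@]12CCCC(C)(C)[C@@H]1CC=C(C)[C@]23CC[C@@](CO[Si](C)(C)C(C)(C)C)(CO)O3 | intermediate
13 | (13R)-16-(tert-butyldimethylsilyloxy)-9α,13-epoxy-15-norlabd-7-en-14-al | C[C@]12CCCC(C)(C)[C@@H]1CC=C(C)[C@]23CC[C@@](CO[Si](C)(C)C(C)(C)C)(C=O)O3 | intermediate
14 | (13S)-16-(tert-butyldimethylsilyloxy)-9α,13-epoxylabd-7-en-14-yne | C[C@]12CCCC(C)(C)[C@@H]1CC=C(C)[C@]23CC[C@@](CO[Si](C)(C)C(C)(C)C)(C#C)O3 | intermediate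
15 | (13S)-16-(tert-butyldimethylsilyloxy)-9α,13-epoxy-7α-(phenylselanyl)labd-14-yn-8β-ol | C[C@]12CCCC(C)(C)[C@@H]1C[C@@H]([Se]c4ccccc4)[C@](C)(O)[C@]23CC[C@@](CO[Si](C)(C)C(C)(C)C)(C#C)O3 | intermediate
16 | (13S)-16-(tert-butyldimethylsilyloxy)-9α,13-epoxylabd-6-en-14-yn-8β-ol | C[C@]12CCCC(C)(C)[C@@H]1C=C[C@](C)(O)[C@]23CC[C@@](CO[Si](C)(C)C(C)(C)C)(C#C)O3 | intermediate
17 | (13S)-16-(tert-butyldimethylsilyloxy)-9α,13-epoxy-8β-(triethylsilyloxy)labd-6-en-14-yne | C[C@]12CCCC(C)(C)[C@@H]1C=C[C@](C)(O[Si](CC)(CC)CC)[C@]23CC[C@@](CO[Si](C)(C)C(C)(C)C)(C#C)O3 | intermediate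
18 | (13S)-16-(tert-butyldimethylsilyloxy)-9α,13-epoxy-8β-(triethylsilyloxy)-6,7-secolabd-14-yne-6,7-dial | O=C[C@H]1C(C)(C)CCC[C@]1(C)[C@@]2(CC[C@@](CO[Si](C)(C)C(C)(C)C)(C#C)O2)[C@@](C)(O[Si](CC)(CC)CC)C=O | intermediate
19 | (13S)-16-(tert-butyldimethylsilyloxy)-9α,13-epoxy-7β-hydroxy-8β-(triethylsilyloxy)labd-14-yn-6-one | O[C@H]1C(=O)[C@H]2C(C)(C)CCC[C@]2(C)[C@@]2(CC[C@@](CO[Si](C)(C)C(C)(C)C)(C#C)O2)[C@@]1(C)O[Si](CC)(CC)CC | intermediate
20 | (13S)-7β-acetoxy-16-(tert-butyldimethylsilyloxy)-9α,13-epoxy-8β-(triethylsilyloxy)labd-14-yn-6-one | CC(=O)O[C@H]1C(=O)[C@H]2C(C)(C)CCC[C@]2(C)[C@@]2(CC[C@@](CO[Si](C)(C)C(C)(C)C)(C#C)O2)[C@@]1(C)O[Si](CC)(CC)CC | intermediate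
21 | (13S)-7β-acetoxy-9α,13-epoxy-8β,16-dihydroxylabd-14-yn-6-one | CC(=O)O[C@H]1C(=O)[C@H]2C(C)(C)CCC[C@]2(C)[C@@]2(CC[C@@](CO)(C#C)O2)[C@@]1(C)O | intermediate
22 | (13S)-7β-acetoxy-9α,13:15,16-diepoxy-8β-hydroxylabd-14-en-6-one (CNP0284584.1) | CC(=O)O[C@H]1C(=O)[C@H]2C(C)(C)CCC[C@]2(C)[C@@]2(CC[C@@]3(C=COC3)O2)[C@@]1(C)O | target

Total step count: 18. Longest linear sequence: 18 steps (from 1; compound 5 enters at step 4).

Steps most likely to fail

Step 15 (key step). The carbene may engage the wrong aldehyde, the ketol may settle as the regioisomeric 7-oxo-6-ol or as a C7 or C5 epimer, or enolisation of the C6 aldehyde may divert material into aldol products. The fallback sets out from 17 and builds the ketol without umpolung: OsO4-catalysed dihydroxylation of the 6-ene from the less shielded α face should give the (13S)-16-(tert-butyldimethylsilyloxy)-9α,13-epoxy-8β-(triethylsilyloxy)labd-14-yne-6α,7α-diol F1; catalytic TEMPO with PhI(OAc)2 should oxidise the less hindered equatorial C6 carbinol to the (13S)-16-(tert-butyldimethylsilyloxy)-9α,13-epoxy-7α-hydroxy-8β-(triethylsilyloxy)labd-14-yn-6-one F2; brief treatment with DBU then epimerises C7 through the enediol to the equatorial alcohol, and the route is rejoined at 19.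

Step 7. Oxidation may occur at the other allylic positions (C11 or the C8 methyl group), or the chromium reagent may open the side-chain epoxide. The fallback sets out from 2 and oxidises at the ester stage, where C11 is deactivated by the ester and no epoxide is present. The same chromium reagent should give methyl 7-oxo-13,14,15,16-tetranorlabd-8-en-12-oate F3. LiAlH4 reduces both carbonyl groups to 13,14,15,16-tetranorlabd-8-ene-7β,12-diol F4. MnO2 reoxidises only the allylic alcohol to 12-hydroxy-13,14,15,16-tetranorlabd-8-en-7-one F5. Appel bromination gives 12-bromo-13,14,15,16-tetranorlabd-8-en-7-one F6. The nickel coupling with 5 gives 16-hydroxy-15-norlabda-8,13(14)-dien-7-one F7. Sharpless epoxidation with L-(+)-diethyl tartrate gives (13S)-13,14-epoxy-16-hydroxy-15-norlabd-8-en-7-one F8. Silylation with TBSCl returns to the route at 9.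

Step 12. The bulky selenium electrophile may add sluggishly to the hindered alkene next to the oxygenated C9, or facial and regiochemical control of the water attack may be poor. The fallback sets out from 14 and uses nucleophilic selenium on an epoxide instead: NBS in aqueous acetone should give, by trans-diaxial opening of the α-bromonium ion at C8, the (13S)-7α-bromo-16-(tert-butyldimethylsilyloxy)-9α,13-epoxylabd-14-yn-8β-ol F9; K2CO3 in MeOH closes it to the (13S)-16-(tert-butyldimethylsilyloxy)-7β,8β:9α,13-diepoxylabd-14-yne F10; sodium phenylselenide (PhSeSePh, NaBH4, EtOH) opens this epoxide at C7 in the trans-diaxial sense, and the route is rejoined at 15, which is oxidised to 16 as before.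

Further compounds

F1 | step 15 | (13S)-16-(tert-butyldimethylsilyloxy)-9α,13-epoxy-8β-(triethylsilyloxy)labd-14-yne-6α,7α-diol | C[C@]12CCCC(C)(C)[C@@H]1[C@@H](O)[C@@H](O)[C@](C)(O[Si](CC)(CC)CC)[C@]23CC[C@@](CO[Si](C)(C)C(C)(C)C)(C#C)O3
F2 | step 15 | (13S)-16-(tert-butyldimethylsilyloxy)-9α,13-epoxy-7α-hydroxy-8β-(triethylsilyloxy)labd-14-yn-6-one | O[C@@H]1C(=O)[C@H]2C(C)(C)CCC[C@]2(C)[C@@]2(CC[C@@](CO[Si](C)(C)C(C)(C)C)(C#C)O2)[C@@]1(C)O[Si](CC)(CC)CC
F3 | step 7 | methyl 7-oxo-13,14,15,16-tetranorlabd-8-en-12-oate | C[C@]12CCCC(C)(C)[C@@H]1CC(=O)C(C)=C2CC(=O)OC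
F4 | step 7 | 13,14,15,16-tetranorlabd-8-ene-7β,12-diol | C[C@]12CCCC(C)(C)[C@@H]1C[C@H](O)C(C)=C2CCO
F5 | step 7 | 12-hydroxy-13,14,15,16-tetranorlabd-8-en-7-one | C[C@]12CCCC(C)(C)[C@@H]1CC(=O)C(C)=C2CCO
F6 | step 7 | 12-bromo-13,14,15,16-tetranorlabd-8-en-7-one | C[C@]12CCCC(C)(C)[C@@H]1CC(=O)C(C)=C2CCBr
F7 | step 7 | 16-hydroxy-15-norlabda-8,13(14)-dien-7-one | C[C@]12CCCC(C)(C)[C@@H]1CC(=O)C(C)=C2CCC(=C)CO
F8 | step 7 | (13S)-13,14-epoxy-16-hydroxy-15-norlabd-8-en-7-one | C[C@]12CCCC(C)(C)[C@@H]1CC(=O)C(C)=C2CC[C@]3(CO)CO3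
F9 | step 12 | (13S)-7α-bromo-16-(tert-butyldimethylsilyloxy)-9α,13-epoxylabd-14-yn-8β-ol | C[C@]12CCCC(C)(C)[C@@H]1C[C@@H](Br)[C@](C)(O)[C@]23CC[C@@](CO[Si](C)(C)C(C)(C)C)(C#C)O3
F10 | step 12 | (13S)-16-(tert-butyldimethylsilyloxy)-7β,8β:9α,13-diepoxylabd-14-yne | C[C@]12CCCC(C)(C)[C@@H]1C[C@@H]4O[C@]4(C)[C@]23CC[C@@](CO[Si](C)(C)C(C)(C)C)(C#C)O3
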